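**Plan**

- Retrosynthesis: the tiglate C–O bond, the carbinol C–H bond (back to the aryl methyl ketone) and the acetate C–O bond are cut first. The ring bond O1–C2 and the O–CH3 bond of the ester are then cut together, which turns the dihydrofuran into a seven-membered aryl lactone (1-benzoxepin-2-one) carrying a cis-4,5-oxirane. The oxirane oxygen, the ring C4=C5 bond (intramolecular Wittig), the aryl ester C–O bond and the formyl C–C bond follow.
- Forward order of rings: the benzene ring is bought; the seven-membered lactone is closed by olefination; the oxirane is added; the five-membered ring is made by contraction of the lactone; acetate, carbinol and tiglate come last.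
- Enabling feature: in the target, O1 and the ester carbonyl carbon are 1,4-related through C2 and the methylidene-bearing carbon, so O1, C(=O), C(=CH2), C2, C3, C3a and C7a can form one seven-membered ring. This lactone masks the phenol, carries the future CO2Me and holds the C2=C3 styrene bond Z, so that its oxirane is cis.
- Stereochemistry: one catalytic epoxidation sets C2 and C3 together; the contraction keeps C3 and inverts C2, which gives the 2,3-cis pair by substrate control; the side-chain carbinol comes from a CBS reduction.

Key step: step 5

Assumption: the facial sense of the epoxidation of 7 is taken from 2,2-dimethyl-2H-chromenes, for which the (S,S)-(salen)MnCl catalyst gives the (3S,4S)-oxirane; this corresponds to (4R,5S)-8.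

**Step 1**
Reactants: 1 4′-hydroxyacetophenone
Product: 2 5-acetyl-2-hydroxybenzaldehyde
Conditions: hexamethylenetetramine, CF3CO2H, 85 °C; then H2O, 60 °C
Reagents that add atoms: hexamethylenetetramine (C1N2CN3CN1CN(C2)C3); water (O)
Why: Duff formylation, in which the iminium ion from hexamethylenetetramine attacks the only free ortho position of the para-blocked phenol and hydrolysis of the benzylic iminium gives the salicylaldehyde, the acetyl group being inert in acid.

**Step 2**
Reactants: 3 2-(bromomethyl)prop-2-enoic acid; 2 5-acetyl-2-hydroxybenzaldehyde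
Product: 5 4-acetyl-2-formylphenyl 2-(bromomethyl)prop-2-enoate, via acid chloride 4 (not isolated)
Conditions: 3, (COCl)2, DMF (cat.), CH2Cl2, 0 °C to rt, evaporate; then 2, 2,6-lutidine, CH2Cl2, −20 to 0 °C
Reagents that add atoms: none
Why: O-acylation of the acidic phenol by the acyl chloride should outrun SN2′ O-alkylation at the allylic bromide, and the hindered base should not quaternize that bromide.

**Step 3**
Reactants: 5 4-acetyl-2-formylphenyl 2-(bromomethyl)prop-2-enoate
Product: 7 7-acetyl-3-methylidene-1-benzoxepin-2(3H)-one (ring C4=C5 bond Z), via phosphonium bromide 6 (not isolated)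
Conditions: PPh3, MeCN, rt; then K2CO3, 18-crown-6 (cat.), MeCN (5 mM), 40 °C
Reagents that add atoms: none
Why: SN2′ quaternization of the 2-(bromomethyl)acrylate gives the allylic phosphonium salt, whose semi-stabilized ylide (more acidic than the methyl ketone) should undergo intramolecular Wittig olefination with the ortho aldehyde through its α-carbon, the seven-membered ring allowing only the Z alkene.

**Step 4**
Reactants: 7 7-acetyl-3-methylidene-1-benzoxepin-2(3H)-one
Product: 8 (4R,5S)-7-acetyl-4,5-epoxy-3-methylidene-4,5-dihydro-1-benzoxepin-2(3H)-one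
Conditions: (S,S)-(salen)MnCl [salen = N,N′-bis(3,5-di-tert-butylsalicylidene)-1,2-cyclohexanediamine dianion] (5 mol%), mCPBA, N-methylmorpholine N-oxide, CH2Cl2, −78 °C
Reagents that add atoms: mCPBA (OOC(=O)c1cccc(Cl)c1)
Why: Jacobsen–Katsuki epoxidation works best on cis-disubstituted, aryl-conjugated cyclic alkenes; the chiral manganese oxo species should deliver oxygen to one face of the Z styrene bond and so set C4 and C5 together as a cis-oxirane, while the electron-poor methylidene group and the aryl ketone stay untouched at −78 °C.

**Step 5**
Reactants: 8 (4R,5S)-7-acetyl-4,5-epoxy-3-methylidene-4,5-dihydro-1-benzoxepin-2(3H)-one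
Product: 10 methyl 2-[(2S,3S)-5-acetyl-3-hydroxy-2,3-dihydro-1-benzofuran-2-yl]prop-2-enoate, via epoxy phenol ester 9 (not isolated)
Conditions: K2CO3 (0.1 equiv), MeOH, −20 to 0 °C; then AcOH
Reagents that add atoms: methanol (CO)
Why: Methoxide cleaves the acyl–oxygen bond of the activated 4-acetylphenyl ester, so the lactone carbonyl becomes the methyl ester and the ring oxygen is freed as a phenoxide (9 as its anion); this phenoxide attacks the allylic oxirane carbon C4 from the side opposite to the oxirane oxygen (intramolecular SN2), and the C5 alkoxide takes a proton from methanol, which returns methoxide and makes the base catalytic. The closest known reaction types are the Perkin coumarin-to-benzofuran ring contraction and the contraction of α-sulfonyloxy lactones to tetrahydrofuran esters, and the closing event itself is the one seen in Corey–Chaykovsky reactions of salicylaldehydes, where an ortho phenoxide opens the oxirane to a 2,3-dihydrobenzofuran-3-ol. The five-membered ring closes in the 5-endo-tet mode with respect to the oxirane, since both oxirane carbons end up in the new ring. C3 of the product keeps the C–O bond and configuration of oxirane carbon C5, C2 is formed with inversion at C4, and because the lactone ring allows only a cis-oxirane, inversion at one carbon should give the 2,3-cis pair, (2S,3S) from (4R,5S). The step needs attack of methoxide at the ester carbonyl in preference to conjugate addition at the methylidene group, which the activated aryl ester and the low standing concentration of methoxide (buffered by the phenol) should secure, and five-membered closure at C4 in preference to seven-membered SN2′ closure at the methylidene carbon, which ring size and the allylic activation of C4 should secure. Methanol protonates the C3 alkoxide at once, which should suppress relactonization and reversal.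

**Step 6**
Reactants: 10 methyl 2-[(2S,3S)-5-acetyl-3-hydroxy-2,3-dihydro-1-benzofuran-2-yl]prop-2-enoate
Product: 11 methyl 2-[(2S,3S)-3-acetoxy-5-acetyl-2,3-dihydro-1-benzofuran-2-yl]prop-2-enoate
Conditions: Ac2O, pyridine, CH2Cl2, 0 °C
Reagents that add atoms: acetic anhydride (CC(=O)OC(C)=O)
Why: O-acetylation of the secondary alcohol without a strongly nucleophilic catalyst should trap the cis hydroxy ester before it lactonizes and should leave the allylic aryl ether next to the acrylate untouched; no stereocenter is involved.

**Step 7**
Reactants: 11 methyl 2-[(2S,3S)-3-acetoxy-5-acetyl-2,3-dihydro-1-benzofuran-2-yl]prop-2-enoate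
Product: 12 methyl 2-[(2S,3S)-3-acetoxy-5-[(1S)-1-hydroxyethyl]-2,3-dihydro-1-benzofuran-2-yl]prop-2-enoate
Conditions: (R)-2-methyl-CBS-oxazaborolidine (20 mol%), catecholborane, toluene, −78 °C; then aq. NaHCO3
Reagents that add atoms: none
Why: CBS reduction, in which the (R)-oxazaborolidine directs hydride to the Re face of the aryl methyl ketone and should give the (S)-carbinol under reagent control, catecholborane at low temperature sparing the acrylate and both esters.

**Step 8**
Reactants: 12 methyl 2-[(2S,3S)-3-acetoxy-5-[(1S)-1-hydroxyethyl]-2,3-dihydro-1-benzofuran-2-yl]prop-2-enoate; 13 (E)-2-methylbut-2-enoyl chloride (tigloyl chloride)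
Product: 14 methyl 2-[(2S,3S)-3-acetoxy-5-[(1S)-1-{[(2E)-2-methylbut-2-enoyl]oxy}ethyl]-2,3-dihydro-1-benzofuran-2-yl]prop-2-enoate
Conditions: pyridine, CH2Cl2, 0 °C to rt
Reagents that add atoms: none
Why: acylation at the hydroxyl oxygen leaves the benzylic C–O bond and its configuration untouched, and the basic medium should prevent acid ionization of the 4-alkoxybenzylic centre.

**Compound list**

1 | 4′-hydroxyacetophenone | CC(=O)c1ccc(O)cc1 | starting material
2 | 5-acetyl-2-hydroxybenzaldehyde | CC(=O)c1ccc(O)c(C=O)c1 | intermediate
3 | 2-(bromomethyl)prop-2-enoic acid | C=C(CBr)C(=O)O | starting material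
4 | 2-(bromomethyl)prop-2-enoyl chloride | C=C(CBr)C(=O)Cl | intermediate
5 | 4-acetyl-2-formylphenyl 2-(bromomethyl)prop-2-enoate | C=C(CBr)C(=O)Oc1ccc(C(C)=O)cc1C=O | intermediate
6 | {2-[(4-acetyl-2-formylphenoxy)carbonyl]prop-2-en-1-yl}triphenylphosphonium bromide | C=C(C[P+](c1ccccc1)(c1ccccc1)c1ccccc1)C(=O)Oc1ccc(C(C)=O)cc1C=O.[Br-] | intermediate
7 | 7-acetyl-3-methylidene-1-benzoxepin-2(3H)-one | C=C1C=Cc2cc(C(C)=O)ccc2OC1=O | intermediate
8 | (4R,5S)-7-acetyl-4,5-epoxy-3-methylidene-4,5-dihydro-1-benzoxepin-2(3H)-one | C=C1C(=O)Oc2ccc(C(C)=O)cc2[C@@H]2O[C@H]12 | intermediate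
9 | methyl 2-[(2R,3S)-3-(5-acetyl-2-hydroxyphenyl)oxiran-2-yl]prop-2-enoate | C=C(C(=O)OC)[C@H]1O[C@H]1c1cc(C(C)=O)ccc1O | intermediate
10 | methyl 2-[(2S,3S)-5-acetyl-3-hydroxy-2,3-dihydro-1-benzofuran-2-yl]prop-2-enoate | C=C(C(=O)OC)[C@@H]1Oc2ccc(C(C)=O)cc2[C@@H]1O | intermediate
11 | methyl 2-[(2S,3S)-3-acetoxy-5-acetyl-2,3-dihydro-1-benzofuran-2-yl]prop-2-enoate | C=C(C(=O)OC)[C@@H]1Oc2ccc(C(C)=O)cc2[C@@H]1OC(C)=O | intermediate
12 | methyl 2-[(2S,3S)-3-acetoxy-5-[(1S)-1-hydroxyethyl]-2,3-dihydro-1-benzofuran-2-yl]prop-2-enoate | C=C(C(=O)OC)[C@@H]1Oc2ccc([C@H](C)O)cc2[C@@H]1OC(C)=O | intermediate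
13 | (E)-2-methylbut-2-enoyl chloride | C/C=C(\C)C(Cl)=O | starting material
14 | methyl 2-[(2S,3S)-3-acetoxy-5-[(1S)-1-{[(2E)-2-methylbut-2-enoyl]oxy}ethyl]-2,3-dihydro-1-benzofuran-2-yl]prop-2-enoate | C=C(C(=O)OC)[C@@H]1Oc2ccc([C@H](C)OC(=O)/C(C)=C/C)cc2[C@@H]1OC(C)=O | target

**Totals**

Total step count: 8. Longest linear sequence: 8 steps (1 to 14).

**Steps most likely to fail**

Step 5. Conjugate addition of methoxide or of the phenoxide at the methylidene carbon (SN2′ opening of the oxirane) may compete with closure at C4. The cis hydroxy ester may lactonize, and the phenoxide may ionize the benzylic C–O bond of the oxirane and so erode the C3 configuration. The fallback separates ring opening from ring closure and sets out from 7. Methanolysis of the aryl lactone before any oxirane is present (K2CO3 cat., MeOH, −20 °C, AcOH quench) should give methyl (3Z)-4-(5-acetyl-2-hydroxyphenyl)-2-methylidenebut-3-enoate F1, the ring having already fixed the Z geometry. Silylation (t-BuMe2SiCl, imidazole, DMF) should give methyl (3Z)-4-[5-acetyl-2-(tert-butyldimethylsilyloxy)phenyl]-2-methylidenebut-3-enoate F2. Jacobsen–Katsuki epoxidation of the Z styrene bond under the conditions of step 4 should give methyl 2-[(2R,3S)-3-[5-acetyl-2-(tert-butyldimethylsilyloxy)phenyl]oxiran-2-yl]prop-2-enoate F3. Buffered fluoride (Bu4NF, AcOH, THF, 0 °C) then frees the phenol, which should open the oxirane at the allylic carbon with inversion; the sequence comes back to the route at 10.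

Step 3. Intermolecular olefination to oligomers, attack through the γ-carbon of the allylic ylide, or cleavage of the aryl ester by the base may lower the ring closure. The fallback sets out from 5 and closes the ring by carbonyl allylation instead of olefination. Indium powder in DMF at rt should convert the allylic bromide into an allylindium species that adds to the ortho aldehyde (intramolecular Barbier reaction) and gives 7-acetyl-5-hydroxy-3-methylidene-4,5-dihydro-1-benzoxepin-2(3H)-one F4. Dehydration of this benzylic alcohol with the Burgess reagent (toluene, 50 °C) should install the ring C4=C5 bond; the sequence comes back to the route at 7.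

Step 4. Facial selectivity on the seven-membered diene lactone may be poor, and stepwise oxygen transfer may lead to bonding at the methylidene terminus. The fallback sets out from 7 and replaces the metal-oxo catalyst by a chiral dioxirane, which transfers oxygen in a concerted way: Shi epoxidation with the glucose-derived oxazolidinone ketone for cis-olefins (used as whichever enantiomer delivers 8), Oxone (2KHSO5·KHSO4·K2SO4), K2CO3/AcOH buffer near pH 8, dimethoxyethane–water, −10 °C. It comes back to the route at 8 and makes no new compound (F0).

**Further compounds**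

F1 | step 5 | methyl (3Z)-4-(5-acetyl-2-hydroxyphenyl)-2-methylidenebut-3-enoate | C=C(/C=C\c1cc(C(C)=O)ccc1O)C(=O)OC
F2 | step 5 | methyl (3Z)-4-[5-acetyl-2-(tert-butyldimethylsilyloxy)phenyl]-2-methylidenebut-3-enoate | C=C(/C=C\c1cc(C(C)=O)ccc1O[Si](C)(C)C(C)(C)C)C(=O)OC
F3 | step 5 | methyl 2-[(2R,3S)-3-[5-acetyl-2-(tert-butyldimethylsilyloxy)phenyl]oxiran-2-yl]prop-2-enoate | C=C(C(=O)OC)[C@H]1O[C@H]1c1cc(C(C)=O)ccc1O[Si](C)(C)C(C)(C)C
F4 | step 3 | 7-acetyl-5-hydroxy-3-methylidene-4,5-dihydro-1-benzoxepin-2(3H)-one (racemic) | C=C1CC(O)c2cc(C(C)=O)ccc2OC1=O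
F0 | step 4 | none | none
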